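## Retrosynthetic overview

1. Numbering (daucane): C1 = ring-fusion C(CH3), C2/C3 = CH2CH2, C4 = C(OH)(iPr), C5 = ring-fusion CH, C6 = CH–O–acyl, C7 = CH2, C8 = C(CH3)=, C9 = =CH, C10 = C=O. Ring A = cyclopentane C1–C5, ring B = cycloheptenone C1, C5–C10, and β = the face of the C1 methyl group.
2. Late stage: the vanillate at C6–O, the C8=C9 bond (the C10 ketone can enolise only towards C9) and the C6 carbinol (reduction directed by C4–OH) are removed. This leads back to a trans-fused 4β-hydroxy-6,10-dione.
3. Key disconnection: C5 is excised from ring B (bonds C5–C6 and C5–C1), so ring B shrinks to a six-membered ring and ring A opens to a side chain ending in a C5 diazo carbon. In the forward direction, one event closes ring A and expands the six-membered ring to ring B.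
4. Enabling feature: quaternary C1 carries C10=O directly and C6=O across C5 alone. Without C5 these are therefore the two equivalent carbonyls of a mirror-symmetric 2,2-disubstituted cyclohexane-1,3-dione. C5 is also bonded to carbinol C4, the only stereocentre set by catalysis, which relays to C1 and C5 and then to C6.
5. Precursor assembly: dione plus vinyl oxirane (Tsuji–Trost), Sharpless epoxidation, hydride opening, oxidation, hydrazone. Ring order: the six-membered carbocycle is bought, then rings A and B form together.

Key step: step 8

Assumption: C8 is carried as an inconsequential epimer mixture up to 15, as are the two ring carbinol carbons of 7, so these centres carry no descriptor and are erased in steps 6 and 11; 5 is drawn as the Z isomer, and the E isomer would converge on the same C4 configuration.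

## Route

Step 1
Reactants: 1 5-methylcyclohexane-1,3-dione
Product: 2 2,5-dimethylcyclohexane-1,3-dione
Conditions: MeI, KOH, H2O/MeOH, 65 °C
Reagents that add atoms: iodomethane, CI
Why: C-alkylation of the stabilised 1,3-dione enolate with the small, soft electrophile in protic medium should favour carbon over oxygen, as in the standard preparation of 2-methyl-1,3-diones.

Step 2
Reactants: 3 4-methylpent-1-en-3-one (isopropyl vinyl ketone)
Product: 4 2-ethenyl-2-(propan-2-yl)oxirane (racemic)
Conditions: Me3SI, NaH, DMSO/THF, 0 °C
Reagents that add atoms: trimethylsulfonium iodide, C[S+](C)C.[I-]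
Why: In the Corey–Chaykovsky reaction the non-stabilised sulfonium ylide adds 1,2 to the enone under kinetic control and closes the oxirane; the racemic centre is erased in step 3.

Step 3
Reactants: 2 2,5-dimethylcyclohexane-1,3-dione; 4 2-ethenyl-2-(propan-2-yl)oxirane
Product: 5 2-[(2Z)-3-(hydroxymethyl)-4-methylpent-2-en-1-yl]-2,5-dimethylcyclohexane-1,3-dione
Conditions: Pd(PPh3)4 (3 mol %), THF, 23 °C
Reagents that add atoms: none
Why: In this Tsuji–Trost alkylation under neutral conditions, zerovalent palladium ionises the vinyl oxirane to an alkoxy π-allyl complex whose alkoxide deprotonates the acidic dione, and the soft enolate should attack the unhindered terminus C2 through carbon (O-allylation is reversible) to build quaternary C1.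

Step 4
Reactants: 5 allylic alcohol
Product: 6 2-{[(2S,3R)-3-(hydroxymethyl)-3-(propan-2-yl)oxiran-2-yl]methyl}-2,5-dimethylcyclohexane-1,3-dione
Conditions: Ti(OiPr)4, D-(−)-diisopropyl tartrate, t-BuOOH, 4 Å MS, CH2Cl2, −20 °C
Reagents that add atoms: tert-butyl hydroperoxide, CC(C)(C)OO
Why: In the Sharpless asymmetric epoxidation the D-(−)-tartrate, which gives (2R)-epoxy alcohols from 2-substituted allylic alcohols whatever the C3 substitution, should set C4 as R, while the second oxirane centre C3 is transient.

Step 5
Reactants: 6 epoxy alcohol
Product: 7 2-[(3R)-3-hydroxy-3-(hydroxymethyl)-4-methylpentyl]-2,5-dimethylcyclohexane-1,3-diol (carbinol epimers)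
Conditions: LiAlH4, THF, 0 → 40 °C; H2O/NaOH work-up
Reagents that add atoms: none
Why: SN2 hydride opening can occur only at the less substituted oxirane carbon C3, so the C4–O bond and its configuration are kept, and both ring ketones are reduced on purpose and restored in step 6.

Step 6
Reactants: 7 tetraol
Product: 8 (2R)-4-(1,4-dimethyl-2,6-dioxocyclohexyl)-2-hydroxy-2-(propan-2-yl)butanal
Conditions: (COCl)2, DMSO, CH2Cl2, −78 °C; Et3N, −78 → 0 °C
Reagents that add atoms: none
Why: Swern oxidation should convert the primary and both secondary carbinols in one operation, without glycol cleavage and without touching the tertiary C4 hydroxyl, and C4 bears no hydrogen and so cannot epimerise.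

Step 7
Reactants: 8 hydroxy aldehyde
Product: 9 (E)-N-tosylhydrazone of 8
Conditions: TsNHNH2 (1.0 equiv), MeOH, 0 → 23 °C
Reagents that add atoms: p-toluenesulfonyl hydrazide, Cc1ccc(cc1)S(=O)(=O)NN
Why: Hydrazone condensation with one equivalent of reagent should take the aldehyde far faster than the two ring ketones, each of which is flanked by quaternary C1.

Step 8
Reactants: 9 tosylhydrazone
Product: 12 4β-hydroxydaucane-6,10-dione (trans-fused; 1β-CH3; 5α-H; 4α-isopropyl), via diazoalkane 10 (not isolated), via diazonium alkoxide betaine 11 (not isolated)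
Conditions: NaH (1.0 equiv), THF, 0 °C; then BnEt3NCl (10 mol %), 1,4-dioxane, 65 °C, 0.01 M
Reagents that add atoms: none
Why: Proposed new method: the hydrazone salt loses sulfinate (Bamford–Stevens) to give the non-stabilised diazoalkane 10, whose nucleophilic carbon C5 adds to one ring carbonyl (C5–C6 bond, 6-exo-trig closure of a transient cyclohexane C1–C2–C3–C4–C5–C6) to give betaine 11, and N2 then leaves while the antiperiplanar C6–C1 bond shifts from C6 to C5, which contracts the transient ring to cyclopentane ring A (closure by 1,2-shift, C1–C5 bond) and inserts C5 into the cyclohexanedione, so that the six-membered ring becomes seven-membered ring B with C6=O restored. The closest known reaction types are the Büchner–Curtius–Schlotterbeck and Tiffeneau–Demjanov one-carbon expansions of cyclic ketones, their intramolecular form with ω-diazoalkyl cycloalkanones, and the intramolecular Schmidt reaction of 2-(azidoalkyl)cycloalkanones, which gives the same fused five–seven topology; what is new is a carbinol-bearing diazoalkane that desymmetrises a 2,2-disubstituted 1,3-dione. C1 is set by the choice between the two diastereotopic carbonyls in a chair-like addition state in which the C4 isopropyl group is equatorial, the C4 hydroxyl is axial and hydrogen-bonds to the attacked carbonyl oxygen, and the chain closes in the cis-ketol sense usual for aldol closures of such triketones (new alkoxide cis to the C1 methyl). C5 is set by the equatorial placement of N2 in that chair followed by inversion at C5 and retention at the migrating C1, which should put H-5 trans to the C1 methyl and cis to isopropyl, that is, the trans ring fusion. The step needs migration of C1 rather than C7, ring expansion rather than oxirane closure, and push from C6 rather than a pinacol shift from C4: an equatorial N2 is antiperiplanar to the C6–C1 ring bond but not to C6–C7 or to the axial C6 alkoxide, and only C6 carries a full alkoxide. C4 bears no hydrogen, so the usual 1,2-hydride shift of alkyl diazo compounds cannot compete, and high dilution should suppress azine formation.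

Step 9
Reactants: 12 hydroxy dione
Product: 13 4β,6α-dihydroxydaucan-10-one
Conditions: Me4NBH(OAc)3, MeCN/AcOH, −30 °C
Reagents that add atoms: none
Why: In the Evans–Saksena reduction the C4β hydroxyl binds boron and should deliver hydride internally to the β face of C6=O (H-6 β, O-6 α), while the C10 ketone sits on the opposite face of ring A, out of reach of this otherwise unreactive hydride.

Step 10
Reactants: 13 diol; 14 4-acetoxy-3-methoxybenzoic acid
Product: 15 4β-hydroxy-10-oxodaucan-6α-yl 4-acetoxy-3-methoxybenzoate
Conditions: DCC, DMAP (cat.), CH2Cl2, 0 → 23 °C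
Reagents that add atoms: none
Why: Steglich esterification should acylate only the secondary C6 hydroxyl, because the tertiary C4 hydroxyl is inert under these conditions and the phenol is masked as its acetate.

Step 11
Reactants: 15 keto ester
Product: 16 4β-hydroxy-10-oxodauc-8-en-6α-yl 4-acetoxy-3-methoxybenzoate
Conditions: IBX, DMSO/fluorobenzene, 75 °C
Reagents that add atoms: none
Why: IBX dehydrogenation of a ketone runs through its enol, and since C1 is quaternary only C9 can enolise, so the C8=C9 enone should form regiospecifically, which erases the C8 centre while the acetate protects the phenol from oxidation.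

Step 12
Reactants: 16 enone acetate
Product: 17 4β-hydroxy-10-oxodauc-8-en-6α-yl 4-hydroxy-3-methoxybenzoate (CNP0136950.2)
Conditions: NH3 (7 M in MeOH), 0 °C
Reagents that add atoms: none
Why: Aminolysis should cleave the activated aryl acetate much faster than the hindered secondary benzoate, and the low temperature should avoid vinylogous elimination of the C6 ester.

## Compound list

1 | 5-methylcyclohexane-1,3-dione | CC1CC(=O)CC(=O)C1 | starting material
2 | 2,5-dimethylcyclohexane-1,3-dione | CC1CC(=O)C(C)C(=O)C1 | intermediate
3 | 4-methylpent-1-en-3-one | C=CC(=O)C(C)C | starting material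
4 | 2-ethenyl-2-(propan-2-yl)oxirane (racemic) | C=CC1(CO1)C(C)C | intermediate
5 | 2-[(2Z)-3-(hydroxymethyl)-4-methylpent-2-en-1-yl]-2,5-dimethylcyclohexane-1,3-dione | CC1CC(=O)C(C)(C/C=C(\CO)C(C)C)C(=O)C1 | intermediate
6 | 2-{[(2S,3R)-3-(hydroxymethyl)-3-(propan-2-yl)oxiran-2-yl]methyl}-2,5-dimethylcyclohexane-1,3-dione | CC1CC(=O)C(C)(C[C@@H]2O[C@@]2(CO)C(C)C)C(=O)C1 | intermediate
7 | 2-[(3R)-3-hydroxy-3-(hydroxymethyl)-4-methylpentyl]-2,5-dimethylcyclohexane-1,3-diol (ring carbinol epimers) | CC1CC(O)C(C)(CC[C@@](O)(C(C)C)CO)C(O)C1 | intermediate
8 | (2R)-4-(1,4-dimethyl-2,6-dioxocyclohexyl)-2-hydroxy-2-(propan-2-yl)butanal | CC1CC(=O)C(C)(CC[C@@](O)(C(C)C)C=O)C(=O)C1 | intermediate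
9 | (E)-N-tosylhydrazone of 8 | CC1CC(=O)C(C)(CC[C@@](O)(C(C)C)/C=N/NS(=O)(=O)c2ccc(C)cc2)C(=O)C1 | intermediate
10 | 2-[(3R)-4-diazo-3-hydroxy-3-(propan-2-yl)butyl]-2,5-dimethylcyclohexane-1,3-dione | CC1CC(=O)C(C)(CC[C@@](O)(C(C)C)C=[N+]=[N-])C(=O)C1 | intermediate
11 | cis-decalin diazonium alkoxide betaine (1-CH3, O-4, N2 on C5 and O-6 all on one face) | C[C@]12CC[C@@](O)(C(C)C)[C@H]([N+]#N)[C@@]1([O-])CC(C)CC2=O | intermediate
12 | 4β-hydroxydaucane-6,10-dione (trans-fused, 1β-CH3, 5α-H) | O=C1CC(C)CC(=O)[C@@]2(C)CC[C@@](O)(C(C)C)[C@H]12 | intermediate
13 | 4β,6α-dihydroxydaucan-10-one | O[C@H]1CC(C)CC(=O)[C@@]2(C)CC[C@@](O)(C(C)C)[C@H]12 | intermediate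
14 | 4-acetoxy-3-methoxybenzoic acid | COc1cc(C(=O)O)ccc1OC(C)=O | starting material
15 | 4β-hydroxy-10-oxodaucan-6α-yl 4-acetoxy-3-methoxybenzoate | COc1cc(C(=O)O[C@H]2CC(C)CC(=O)[C@@]3(C)CC[C@@](O)(C(C)C)[C@H]23)ccc1OC(C)=O | intermediate
16 | 4β-hydroxy-10-oxodauc-8-en-6α-yl 4-acetoxy-3-methoxybenzoate | COc1cc(C(=O)O[C@H]2CC(C)=CC(=O)[C@@]3(C)CC[C@@](O)(C(C)C)[C@H]23)ccc1OC(C)=O | intermediate
17 | 4β-hydroxy-10-oxodauc-8-en-6α-yl 4-hydroxy-3-methoxybenzoate (CNP0136950.2) | COc1cc(C(=O)O[C@H]2CC(C)=CC(=O)[C@@]3(C)CC[C@@](O)(C(C)C)[C@H]23)ccc1O | target

Total step count: 12. Longest linear sequence: 11 steps (1 or 3 to 17).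

## Steps most likely to fail

**Step 8.**
- What may go wrong: the diazoalkane may be lost before it reaches the hindered carbonyl, through azine formation, carbene-type decay or protonation. The betaine may also collapse by oxirane closure or with poor choice between the two carbonyls.
- Fallback with known chemistry, from 8 back to 12: SmI2 (THF/t-BuOH, −78 °C) should effect a chelated keto–aldehyde pinacol cyclisation onto one ring carbonyl to give the all-cis decalin triol ketone F1. MsCl/pyridine should sulfonylate its only secondary hydroxyl to give the C5 mesylate F2. The equatorial leaving group of F2 is antiperiplanar to C6–C1, so KOtBu should trigger the classical semipinacol hydronaphthalene-to-hydroazulene shift to 12.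

**Step 9.**
- What may go wrong: facial selectivity may be poor, because the tertiary hydroxyl may exchange slowly with boron and the C1 methyl opposes approach to the β face. Undirected attack from the α face could then take over.
- Fallback, from 12 back to 15: this preference is used instead of fought. Narasaka–Prasad reduction (Et2BOMe, NaBH4, THF/MeOH, −78 °C) activates only the chelated C6 ketone, and external hydride from the α face should give the 6-epimeric diol F3. Mitsunobu esterification of F3 with acid 14 (PPh3, DIAD) inverts C6 and rejoins the route at 15.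

**Step 5.**
- What may go wrong: retro-aldol ring cleavage of the β-alkoxy ketone aluminates, or sluggish oxirane opening next to the fully substituted carbon.
- Fallback, from 6 back to 8, which leaves the dione untouched: MgI2 should open the oxirane at C3 to the iodohydrin F4. Bu3SnH/AIBN removes iodine by a radical chain to give the diol dione F5. TEMPO/PhI(OAc)2 oxidises only the primary alcohol, which gives 8 and bypasses 7.

## Further compounds

F1 | step 8 | all-cis decalin triol ketone (C5–C6 bond formed; 1-CH3, O-4, O-5, O-6 on one face) | C[C@]12CC[C@@](O)(C(C)C)[C@H](O)[C@@]1(O)CC(C)CC2=O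
F2 | step 8 | C5 mesylate of F1 | C[C@]12CC[C@@](O)(C(C)C)[C@H](OS(C)(=O)=O)[C@@]1(O)CC(C)CC2=O
F3 | step 9 | 4β,6β-dihydroxydaucan-10-one (6-epimeric diol) | O[C@@H]1CC(C)CC(=O)[C@@]2(C)CC[C@@](O)(C(C)C)[C@H]12
F4 | step 5 | C3 iodohydrin from 6 | CC1CC(=O)C(C)(C[C@@H](I)[C@](O)(CO)C(C)C)C(=O)C1
F5 | step 5 | 2-[(3R)-3-hydroxy-3-(hydroxymethyl)-4-methylpentyl]-2,5-dimethylcyclohexane-1,3-dione | CC1CC(=O)C(C)(CC[C@@](O)(C(C)C)CO)C(=O)C1
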